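## Structural features

The target is an achiral tridepside. Three benzene rings of the orsellinate type (ring A, ring B, ring C) each carry a carboxyl carbon on C1, oxygen on C2 and C4, and a methyl on C6. They are joined by two aryl ester bonds: ring B C1 carbonyl to ring A O4, and ring C C1 carbonyl to ring B O4. Ring A ends in a methyl ester, rings A and B carry methyl ethers on O2, and ring C keeps both phenols free, its O2–H hydrogen-bonded to the neighbouring ester carbonyl. There is no stereocentre, so no adjacent stereocentres have to be considered. The fragile groups are the two aryl esters, which are activated acyl donors open to hydroxide, alkoxide and phenoxide-induced acyl migration; strongly basic or nucleophilic operations must therefore precede their formation. The real difficulty is twofold: every carboxyl carbon lies between two ortho substituents, which slows both ester formation and ester hydrolysis, and on rings A and B the two ring oxygens must be told apart (O2 methylated, O4 free or acylated). The key step exploits the pattern of ring A (shared by ring B): C1 with its ester, flanked by C2–OMe and C6–Me, maps onto C5, C4 and C6 of a 4-methoxy-6-methyl-2-pyrone-5-carboxylate, C3 comes from pyrone C3, and a ketene acetal supplies C4 with its oxygen and C5.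

## Logic of the disconnections

**23 ⇒ 22.** The two O–H bonds of ring C are traced back to O–CH2Ph bonds. The ring C phenols must be masked while its carboxyl is activated, and benzyl is removed under neutral reducing conditions that spare both depside links. The skeleton is unchanged, but the acyl partner becomes unambiguous. The forward step must cleave two benzyl ethers without touching three esters, which calls for a neutral, non-nucleophilic medium.

**22 ⇒ 20 + 17.** The ester C(=O)–O bond between the ring C carbonyl and ring B O4 is cut. It is the only bond joining ring C to the rest, and cutting it is convergent: a three-ring compound becomes a two-ring phenol and a one-ring acid. The forward step must acylate a phenol with a di-ortho-substituted acid without generating a phenoxide that could scramble the aryl ester already present in 17.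

**20 ⇒ 19 ⇒ 18.** The two benzyl O–C bonds are cut and the free acid is traced to its methyl ester. Commercial 18 already holds the complete carbon and oxygen pattern of ring C. The forward steps demand forcing alkylation of the chelated 2-OH and forcing hydrolysis of a hindered ester, both acceptable because no depside bond exists at that stage.

**17 ⇒ 16 ⇒ 14 + 12.** The ring B O4–H is traced to its benzyl ether, then the ester C(=O)–O bond between the ring B carbonyl and ring A O4 is cut. Protection of ring B O4 prevents self-acylation of a hydroxy acid. The two-ring compound falls into two monocyclic pieces of identical skeleton. The demands are those of the later esterification, plus a hydrogenolysis that leaves the new aryl ester alone.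

**14 ⇒ 13 ⇒ 12.** The benzyl O–C bond is cut and the acid is traced to the methyl ester. Compounds 14 and 12 differ only in the state of O4 and of the carboxyl, so one ring synthesis serves rings A and B. The hindered ester must be hydrolysed before any depside bond is present.

**12 ⇒ 5 + 8 (through 9, 10, 11).** Ring A bonds C3–C4 and C5–C6 are cut. The O2 methyl arrives on 5, and O4 arrives from 8 as a silyl ether that falls off in work-up, so no selective protection is needed. A tetrasubstituted benzene is reduced to a monocyclic pyrone and a two-carbon unit. The forward step needs the regiochemistry CH2-to-C6 and acetal-carbon-to-C3, and enough thermal drive for a deactivated diene without destroying 8.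

**5 ⇒ 4 ⇒ 1 + 2 (through 3).** The O4–CH3 bond is cut, then the pyrone ring at C4–C5 and O1–C2. Compound 1 supplies C5, C6, the methyl and the ester; 2 supplies C2, C3 and C4. The heterocycle reduces to two commodity chemicals. C-acylation must precede lactonisation, and methylation must go to O4 and not to the lactone carbonyl oxygen.

**8 ⇒ 6 (through 7).** One O–Si bond is cut; 6 already carries the other. The forward step requires kinetic enolisation at low temperature and silylation on oxygen.

## Other disconnections considered

**Alternative 1:** Ring C is taken apart completely at C1–C2, C2–C3, C4–C5 and C5–C6. The precursors are the (2E)-5-diazo-3-methyl-4-oxopent-2-enoate ester of 17 (A2) and (triisopropylsilyloxy)ethyne (A3).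
- **Forward key step:** Irradiation of A2 would trigger a Wolff rearrangement to a vinylketene. (2+2) Addition of A3, four-electron ring opening of the cyclobutenone, six-electron closure and tautomerisation (Danheiser benzannulation) would give A1, the ring C 4-O-silyl ether of the target.
- **In favour:** The regiochemistry is built in: the ketene carbon becomes C2–OH and the silyloxy carbon becomes C4. Ring C needs no benzyl groups. The acyl group placed on 17 is an unhindered enoate, not a di-ortho-substituted benzoate; on this point the alternative is better than step 11.
- **Against:** Ring C is the one ring that can be bought complete as 18, so building it atom by atom gains nothing. A2 requires differentiation of the two carboxyls of an unsymmetrical C5 diacid and installation of a diazo group beside an aryl ester. The irradiation acts on a substrate with two aryl benzoate chromophores, which may undergo photo-Fries migration. A ketene lacking an α-substituent tends to dimerise. A1 still has to be desilylated in the presence of two depside links.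
- **Comparison:** Both plans end in one deprotection and are equal there. The alternative is mechanistically more intricate, a cascade of four pericyclic events against an acyl transfer. It is longer: it still needs 17 and adds at least five operations where the chosen plan needs four.

**Alternative 2:** The ring B C1–carbonyl bond and the carbonyl–O bond to ring A are cut together. The three components are the aryl iodide 4-iodo-3-methoxy-5-methylphenyl 2,4-bis(benzyloxy)-6-methylbenzoate (A5), carbon monoxide (A6) and 12.
- **Forward key step:** Oxidative addition of A5 to bisphosphine-ligated zerovalent palladium, insertion of A6 and capture of the aroyl–palladium species by the phenol 12 with an amine base would give A4, which is the same compound as 22.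
- **In favour:** No ring B carboxylic acid is needed, so the benzylation, hindered saponification, first esterification and intermediate hydrogenolysis (steps 5 to 8) disappear. On step economy the alternative is better, by about two steps in the longest line. The end game, one hydrogenolysis of A4, is equal to step 12.
- **Against:** The C–I bond lies between a methoxy and a methyl group, which slows oxidative addition and the acyl transfer. Phenols are weak nucleophiles towards aroyl–palladium and need heat and base, conditions under which the aryl ester already in A5 can exchange with the phenoxide of 12. Preparing A5 needs a regioselective iodination para to the phenol oxygen against two open ortho positions. A6 is a toxic gas.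
- **Comparison:** The alternative is shorter but carries more mechanistic risk at the decisive bond. It still needs 12 and 20, so it would replace the middle of the chosen route and not its ring synthesis.

**Alternative 3:** Ring B bonds C1–C2 and C5–C6 are cut. The precursors are the but-2-ynoate ester of 12 (A8) and 1,1-dimethoxy-3-(trimethylsilyloxy)buta-1,3-diene (A9).
- **Forward key step:** In a normal-demand Diels–Alder reaction the CH2 terminus of A9 would bond to the methyl-bearing alkyne carbon of A8 and the acetal carbon to the ester-bearing carbon. Loss of one methoxy group as its alcohol and of the silyl group would give A7, which is the same compound as 17.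
- **In favour:** Ring B is formed directly on the ring A oxygen as the free phenol. The O2 methyl comes from the acetal and O4 from the silyl enol ether, so the oxygens are differentiated by origin, the equal of the chosen key step. The acylation that makes A8 is unhindered, which is better than step 7. Steps 5 to 8 shrink to two operations, so on step economy the alternative is better by two steps.
- **Against:** A β-methyl alkynoate is a sluggish dienophile. A9 is sensitive to heat and moisture and needs its own preparation. As a ketene acetal nucleophile it may attack the aryl ester of A8 or add in Michael fashion without closing. The ring A fragment is committed before the uncertain step. Compound 12 must still be made, so two different cycloadditions would need development where the chosen plan feeds two rings from one.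
- **Comparison:** This is the strongest alternative and could be combined with the chosen key step. The chosen plan trades two extra, routine steps for a single ring-forming reaction run on simple material.

Key step: step 4

Remark on the chemistry: atom mapping of the cycloaddition (pyrone C4–OMe to ring A C2, pyrone C3 to C3, acetal carbon to C4, CH2 to C5, pyrone C6–Me to C6) agrees with the structures of 5, 8 and 12, so no structure needed correction.

Remark on the chemistry: compound 18 (methyl orsellinate) is assumed to be purchased, as are 1, 2 and 6.

## Route

**Step 1**
Reactants: 1 methyl acetoacetate; 2 malonyl dichloride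
Product: 4 methyl 4-hydroxy-6-methyl-2-oxo-2H-pyran-5-carboxylate, via C-acylated acid chloride 3 (not isolated)
Conditions: CH2Cl2, 0 °C → reflux, N2 purge (−HCl)
Reagents that add atoms: none
Why: Condensation of a β-keto ester with malonyl dichloride to a 4-hydroxy-2-pyrone is a known reaction type: the enol of 1 is C-acylated at C2 to give 3, whose acetyl enol oxygen closes the six-membered lactone on the second acyl chloride, and tautomerisation gives 4.

**Step 2**
Reactants: 4 methyl 4-hydroxy-6-methyl-2-oxo-2H-pyran-5-carboxylate
Product: 5 methyl 4-methoxy-6-methyl-2-oxo-2H-pyran-5-carboxylate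
Conditions: Me2SO4, K2CO3, acetone, reflux
Reagents that add atoms: dimethyl sulfate, COS(=O)(=O)OC
Why: Williamson-type O-methylation of the acidic 4-hydroxy group (a vinylogous carboxylic acid); carbonate with a hard methylating agent should favour the 4-methoxy-2-pyrone over the 2-methoxy-4-pyrone isomer, as is usual for 4-hydroxy-6-methyl-2-pyrones.

**Step 3**
Reactants: 6 trimethylsilyl acetate
Product: 8 1,1-bis(trimethylsilyloxy)ethene, via lithium silyl ester enolate 7 (not isolated)
Conditions: LiN(iPr)2 (LDA), THF, −78 °C; Me3SiCl, −78 °C → rt; distillation
Reagents that add atoms: chlorotrimethylsilane, C[Si](C)(C)Cl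
Why: Kinetic deprotonation of the silyl ester gives enolate 7, which the oxophilic silicon electrophile traps on oxygen; this is the standard preparation of ketene bis(silyl) acetals.

**Step 4**
Reactants: 5 methyl 4-methoxy-6-methyl-2-oxo-2H-pyran-5-carboxylate; 8 1,1-bis(trimethylsilyloxy)ethene
Product: 12 methyl 4-hydroxy-2-methoxy-6-methylbenzoate, via bridged lactone cycloadduct 9 (not isolated), via bis(silyloxy)cyclohexadiene 10 (not isolated), via aryl trimethylsilyl ether 11 (not isolated)
Conditions: 8 (4 equiv), toluene, sealed tube, 130 °C; then 1 M HCl, THF, rt
Reagents that add atoms: none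
Why: Inverse-electron-demand Diels–Alder reaction: the diene C3=C4–C5=C6 of 5, made electron-poor by the lactone carbonyl and the C5 ester, accepts the electron-rich alkene 8, the CH2 carbon of 8 bonding to C6 and the acetal carbon to C3 to give the bridged lactone 9. Retro-(4+2) extrusion of CO2 from 9 gives diene 10, 1,2-elimination of trimethylsilanol across the former ketene acetal carbons aromatises it to 11, and the aryl silyl ether is hydrolysed in the acidic work-up to 12. The closest known reaction type is the cycloaddition of 2-pyrone-5-carboxylates (coumalates) with ketene acetals, which gives 4-oxygenated benzoates after loss of CO2 and an alcohol. The one ring formed, benzene ring A, is closed by intermolecular (4+2) annulation across pyrone C3 and C6; should the addition be stepwise, conjugate addition at C6 is followed by six-membered closure of the glutaconate-type anion through C3 onto the bis(silyloxy)carbenium carbon, the four-membered closure through C5 being no competitor. No stereocentre is created in 12; the two bridgehead centres of racemic 9 disappear with CO2 loss and aromatisation. The step needs regioselectivity, new oxygen para and not meta to the ester, and the polarisation of 5 secures it: C6 is β to the ester and vinylogously conjugated to the lactone carbonyl and so is the most electrophilic carbon, while C3, the β-carbon of the C4 enol ether, is the natural partner of the electrophilic acetal carbon. It also needs the cycloaddition to outrun thermal O-to-C silyl migration and hydrolysis of 8, which is addressed by an excess of 8, strict exclusion of moisture and acid, and a temperature high enough for a diene deactivated by its 4-methoxy and 6-methyl groups. Because the C2 methoxy comes from the pyrone and the C4 oxygen from 8, the two ring oxygens are differentiated by origin.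

**Step 5**
Reactants: 12 methyl 4-hydroxy-2-methoxy-6-methylbenzoate
Product: 13 methyl 4-(benzyloxy)-2-methoxy-6-methylbenzoate
Conditions: BnBr, K2CO3, acetone, reflux
Reagents that add atoms: benzyl bromide, BrCc1ccccc1
Why: Williamson etherification of the only free OH, a phenol made more acidic by the para ester.

**Step 6**
Reactants: 13 methyl 4-(benzyloxy)-2-methoxy-6-methylbenzoate
Product: 14 4-(benzyloxy)-2-methoxy-6-methylbenzoic acid
Conditions: KOH, DMSO/H2O, 90 °C; then aq. HCl
Reagents that add atoms: potassium hydroxide, [K+].[OH-]
Why: Saponification of a benzoate with two ortho substituents needs poorly solvated hydroxide at elevated temperature; the aryl methyl and benzyl ethers are inert to hydroxide and no aryl ester is present yet.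

**Step 7**
Reactants: 14 4-(benzyloxy)-2-methoxy-6-methylbenzoic acid; 12 methyl 4-hydroxy-2-methoxy-6-methylbenzoate
Product: 16 3-methoxy-4-(methoxycarbonyl)-5-methylphenyl 4-(benzyloxy)-2-methoxy-6-methylbenzoate, via mixed trifluoroacetic anhydride 15 (not isolated)
Conditions: (CF3CO)2O, toluene, rt
Reagents that add atoms: none
Why: Depside esterification through the mixed anhydride 15: the electron-rich, di-ortho-substituted aroyl group ionises towards an acylium-like species whose linear geometry escapes the ortho shielding, so the phenol 12 is O-acylated under acidic, non-nucleophilic conditions that spare the methyl ester and the ethers.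

**Step 8**
Reactants: 16 3-methoxy-4-(methoxycarbonyl)-5-methylphenyl 4-(benzyloxy)-2-methoxy-6-methylbenzoate
Product: 17 3-methoxy-4-(methoxycarbonyl)-5-methylphenyl 4-hydroxy-2-methoxy-6-methylbenzoate
Conditions: H2 (1 atm), 10% Pd/C, EtOAc, rt
Reagents that add atoms: none
Why: Hydrogenolysis of a benzyl aryl ether; aryl esters, the methyl ester and methyl ethers are not reduced under these neutral conditions, and the non-nucleophilic solvent avoids transesterification of the depside link.

**Step 9**
Reactants: 18 methyl 2,4-dihydroxy-6-methylbenzoate (methyl orsellinate)
Product: 19 methyl 2,4-bis(benzyloxy)-6-methylbenzoate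
Conditions: BnBr (2.5 equiv), K2CO3, DMF, 70 °C
Reagents that add atoms: benzyl bromide, BrCc1ccccc1
Why: Double Williamson benzylation; the hydrogen-bonded 2-OH reacts more slowly than the 4-OH, hence the excess reagent and warm dipolar solvent.

**Step 10**
Reactants: 19 methyl 2,4-bis(benzyloxy)-6-methylbenzoate
Product: 20 2,4-bis(benzyloxy)-6-methylbenzoic acid
Conditions: KOH, DMSO/H2O, 90 °C; then aq. HCl
Reagents that add atoms: potassium hydroxide, [K+].[OH-]
Why: Saponification of a hindered benzoate as in step 6; the benzyl ethers are stable to hydroxide.

**Step 11**
Reactants: 20 2,4-bis(benzyloxy)-6-methylbenzoic acid; 17 3-methoxy-4-(methoxycarbonyl)-5-methylphenyl 4-hydroxy-2-methoxy-6-methylbenzoate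
Product: 22 3-methoxy-4-{[3-methoxy-4-(methoxycarbonyl)-5-methylphenoxy]carbonyl}-5-methylphenyl 2,4-bis(benzyloxy)-6-methylbenzoate, via mixed trifluoroacetic anhydride 21 (not isolated)
Conditions: (CF3CO)2O, toluene, rt
Reagents that add atoms: none
Why: Mixed-anhydride depside esterification as in step 7; the medium stays acidic, so no phenoxide is formed that could induce acyl migration of the aryl ester already present in 17.

**Step 12**
Reactants: 22 3-methoxy-4-{[3-methoxy-4-(methoxycarbonyl)-5-methylphenoxy]carbonyl}-5-methylphenyl 2,4-bis(benzyloxy)-6-methylbenzoate
Product: 23 3-methoxy-4-{[3-methoxy-4-(methoxycarbonyl)-5-methylphenoxy]carbonyl}-5-methylphenyl 2,4-dihydroxy-6-methylbenzoate (target)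
Conditions: H2 (1 atm), 10% Pd/C, EtOAc, rt
Reagents that add atoms: none
Why: Hydrogenolysis of both benzyl ethers releases the two phenols of ring C under neutral conditions that leave both depside links and the methyl ester intact.

## Compound list

1 | methyl acetoacetate (methyl 3-oxobutanoate) | COC(=O)CC(C)=O | starting material
2 | malonyl dichloride | O=C(Cl)CC(Cl)=O | starting material
3 | methyl 2-acetyl-5-chloro-3,5-dioxopentanoate | COC(=O)C(C(C)=O)C(=O)CC(=O)Cl | intermediate (not isolated)
4 | methyl 4-hydroxy-6-methyl-2-oxo-2H-pyran-5-carboxylate | COC(=O)c1c(C)oc(=O)cc1O | intermediate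
5 | methyl 4-methoxy-6-methyl-2-oxo-2H-pyran-5-carboxylate | COC(=O)c1c(C)oc(=O)cc1OC | intermediate
6 | trimethylsilyl acetate | CC(=O)O[Si](C)(C)C | starting material
7 | lithium 1-(trimethylsilyloxy)ethenolate | [Li+].[O-]C(=C)O[Si](C)(C)C | intermediate (not isolated)
8 | 1,1-bis(trimethylsilyloxy)ethene | C=C(O[Si](C)(C)C)O[Si](C)(C)C | intermediate
9 | methyl 5-methoxy-1-methyl-3-oxo-8,8-bis(trimethylsilyloxy)-2-oxabicyclo[2.2.2]oct-5-ene-6-carboxylate (racemic; bridgehead configuration fixed by the bicycle) | CC12OC(=O)C(C(OC)=C1C(=O)OC)C(O[Si](C)(C)C)(O[Si](C)(C)C)C2 | intermediate (not isolated)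
10 | methyl 6-methoxy-2-methyl-4,4-bis(trimethylsilyloxy)cyclohexa-1,5-diene-1-carboxylate | COC(=O)C1=C(C)CC(O[Si](C)(C)C)(O[Si](C)(C)C)C=C1OC | intermediate (not isolated)
11 | methyl 2-methoxy-6-methyl-4-(trimethylsilyloxy)benzoate | COC(=O)c1c(C)cc(O[Si](C)(C)C)cc1OC | intermediate (not isolated)
12 | methyl 4-hydroxy-2-methoxy-6-methylbenzoate | COC(=O)c1c(C)cc(O)cc1OC | intermediate
13 | methyl 4-(benzyloxy)-2-methoxy-6-methylbenzoate | COC(=O)c1c(C)cc(OCc2ccccc2)cc1OC | intermediate
14 | 4-(benzyloxy)-2-methoxy-6-methylbenzoic acid | OC(=O)c1c(C)cc(OCc2ccccc2)cc1OC | intermediate
15 | 4-(benzyloxy)-2-methoxy-6-methylbenzoic trifluoroacetic anhydride | O=C(OC(=O)C(F)(F)F)c1c(C)cc(OCc2ccccc2)cc1OC | intermediate (not isolated)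
16 | 3-methoxy-4-(methoxycarbonyl)-5-methylphenyl 4-(benzyloxy)-2-methoxy-6-methylbenzoate | COC(=O)c1c(C)cc(OC(=O)c2c(C)cc(OCc3ccccc3)cc2OC)cc1OC | intermediate
17 | 3-methoxy-4-(methoxycarbonyl)-5-methylphenyl 4-hydroxy-2-methoxy-6-methylbenzoate | COC(=O)c1c(C)cc(OC(=O)c2c(C)cc(O)cc2OC)cc1OC | intermediate
18 | methyl 2,4-dihydroxy-6-methylbenzoate (methyl orsellinate) | COC(=O)c1c(C)cc(O)cc1O | starting material
19 | methyl 2,4-bis(benzyloxy)-6-methylbenzoate | COC(=O)c1c(C)cc(OCc2ccccc2)cc1OCc1ccccc1 | intermediate
20 | 2,4-bis(benzyloxy)-6-methylbenzoic acid | OC(=O)c1c(C)cc(OCc2ccccc2)cc1OCc1ccccc1 | intermediate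
21 | 2,4-bis(benzyloxy)-6-methylbenzoic trifluoroacetic anhydride | O=C(OC(=O)C(F)(F)F)c1c(C)cc(OCc2ccccc2)cc1OCc1ccccc1 | intermediate (not isolated)
22 | 3-methoxy-4-{[3-methoxy-4-(methoxycarbonyl)-5-methylphenoxy]carbonyl}-5-methylphenyl 2,4-bis(benzyloxy)-6-methylbenzoate | COC(=O)c1c(C)cc(OC(=O)c2c(C)cc(OC(=O)c3c(C)cc(OCc4ccccc4)cc3OCc3ccccc3)cc2OC)cc1OC | intermediate
23 | 3-methoxy-4-{[3-methoxy-4-(methoxycarbonyl)-5-methylphenoxy]carbonyl}-5-methylphenyl 2,4-dihydroxy-6-methylbenzoate | COC(=O)c1c(C)cc(OC(=O)c2c(C)cc(OC(=O)c3c(C)cc(O)cc3O)cc2OC)cc1OC | target

## Step count and least certain steps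

Total step count: 12. Longest linear sequence: 9 steps (steps 1, 2, 4, 5, 6, 7, 8, 11, 12). Step 3 and steps 9 and 10 are side branches.

**Step 4 (key step).**
- Risk: the cycloaddition may be too slow, because the 4-methoxy group donates into the diene and the 6-methyl group crowds the carbon that must be attacked. Thermal O-to-C silyl migration or adventitious hydrolysis of 8 could then consume the dienophile first. Conjugate addition without ring closure, or opening of the bridged lactone without loss of CO2, are further ways for the sequence to stall.
- Fallback: this abandons ring construction and differentiates the two oxygens of a preformed ring through the hydrogen bond. It sets out from 18. Selective benzylation of the non-chelated 4-OH (BnBr 1 equiv, K2CO3, acetone, reflux) should give methyl 4-(benzyloxy)-2-hydroxy-6-methylbenzoate F1. Methylation of the chelated 2-OH (MeI, K2CO3, DMF, 60 °C) comes back to the route at 13. Hydrogenolysis of a portion of 13 (H2, Pd/C, EtOAc) gives 12.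

**Step 1.**
- Risk: self-condensation of 2, or O-acylation and double acylation of 1, may compete with the C-acylation and lactonisation sequence, and the hydrogen chloride formed may degrade the product.
- Fallback: the two bond formations are separated. It sets out from 1. Magnesium-mediated C-acylation (MgCl2, pyridine, CH2Cl2, 0 °C) with methyl 3-chloro-3-oxopropanoate should give dimethyl 2-acetyl-3-oxopentanedioate F2. Acid-promoted enol lactonisation with loss of methanol (cat. TsOH, toluene, reflux) comes back at 4. Acid is chosen over base to avoid carbocyclic Claisen-type closure.

**Step 6.**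
- Risk: acyl–oxygen cleavage may be incomplete because the two ortho substituents shield the carbonyl from hydroxide.
- Fallback: the ester is cleaved at the alkyl–oxygen bond instead. It sets out from 13. SN2 attack of iodide on the ester methyl group (LiI, EtOAc, reflux; acidic work-up) is not affected by the ortho substituents and comes back at 14. No new compound is formed on the way (F0).

**Step 7.**
- Risk: acyl transfer to a phenol deactivated by its para ester may be slow, allowing O-trifluoroacetylation of 12 or acid-induced loss of the benzyl group from 14 or 15 to compete.
- Fallback: activation as an isolated acyl chloride with nucleophilic catalysis. It sets out from 14. Oxalyl chloride and catalytic DMF in CH2Cl2 should give 4-(benzyloxy)-2-methoxy-6-methylbenzoyl chloride F3. Reaction with 12, Et3N and DMAP in CH2Cl2 comes back at 16.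

**Step 11.**
- Risk: the same slow acyl transfer, made worse by the bulkier ortho benzyloxy group, with possible participation of that ether oxygen leading to loss of benzyl. Any drift towards basic conditions would risk acyl migration in 17.
- Fallback: it sets out from 20. Oxalyl chloride and catalytic DMF should give 2,4-bis(benzyloxy)-6-methylbenzoyl chloride F4. Coupling with 17 under Et3N and DMAP in CH2Cl2 at 0 °C, with base kept to the minimum, comes back at 22.

## Further compounds

F1 | step 4 | methyl 4-(benzyloxy)-2-hydroxy-6-methylbenzoate | COC(=O)c1c(C)cc(OCc2ccccc2)cc1O
F2 | step 1 | dimethyl 2-acetyl-3-oxopentanedioate | COC(=O)CC(=O)C(C(C)=O)C(=O)OC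
F0 | step 6 | none | none
F3 | step 7 | 4-(benzyloxy)-2-methoxy-6-methylbenzoyl chloride | O=C(Cl)c1c(C)cc(OCc2ccccc2)cc1OC
F4 | step 11 | 2,4-bis(benzyloxy)-6-methylbenzoyl chloride | O=C(Cl)c1c(C)cc(OCc2ccccc2)cc1OCc1ccccc1
A1 | alternative 1 | 3-methoxy-4-{[3-methoxy-4-(methoxycarbonyl)-5-methylphenoxy]carbonyl}-5-methylphenyl 2-hydroxy-6-methyl-4-(triisopropylsilyloxy)benzoate | COC(=O)c1c(C)cc(OC(=O)c2c(C)cc(OC(=O)c3c(C)cc(O[Si](C(C)C)(C(C)C)C(C)C)cc3O)cc2OC)cc1OC
A2 | alternative 1 | 3-methoxy-4-{[3-methoxy-4-(methoxycarbonyl)-5-methylphenoxy]carbonyl}-5-methylphenyl (2E)-5-diazo-3-methyl-4-oxopent-2-enoate | COC(=O)c1c(C)cc(OC(=O)c2c(C)cc(OC(=O)/C=C(\C)C(=O)C=[N+]=[N-])cc2OC)cc1OC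
A3 | alternative 1 | (triisopropylsilyloxy)ethyne | C#CO[Si](C(C)C)(C(C)C)C(C)C
A4 | alternative 2 | 3-methoxy-4-{[3-methoxy-4-(methoxycarbonyl)-5-methylphenoxy]carbonyl}-5-methylphenyl 2,4-bis(benzyloxy)-6-methylbenzoate (identical with 22) | COC(=O)c1c(C)cc(OC(=O)c2c(C)cc(OC(=O)c3c(C)cc(OCc4ccccc4)cc3OCc3ccccc3)cc2OC)cc1OC
A5 | alternative 2 | 4-iodo-3-methoxy-5-methylphenyl 2,4-bis(benzyloxy)-6-methylbenzoate | COc1cc(OC(=O)c2c(C)cc(OCc3ccccc3)cc2OCc2ccccc2)cc(C)c1I
A6 | alternative 2 | carbon monoxide | [C-]#[O+]
A7 | alternative 3 | 3-methoxy-4-(methoxycarbonyl)-5-methylphenyl 4-hydroxy-2-methoxy-6-methylbenzoate (identical with 17) | COC(=O)c1c(C)cc(OC(=O)c2c(C)cc(O)cc2OC)cc1OC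
A8 | alternative 3 | 3-methoxy-4-(methoxycarbonyl)-5-methylphenyl but-2-ynoate | COC(=O)c1c(C)cc(OC(=O)C#CC)cc1OC
A9 | alternative 3 | 1,1-dimethoxy-3-(trimethylsilyloxy)buta-1,3-diene | COC(OC)=CC(=C)O[Si](C)(C)C
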